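**Retrosynthetic overview**

1. The target is fisetinidol-(4α→8)-afzelechin. The last C–C bond made is C4 (ring C, upper unit)–C8 (ring D, lower unit): the upper C4 benzylic cation is captured by benzylated (+)-afzelechin anti to O3, and global debenzylation follows.
2. Ring C of the upper unit is closed in one annulation that makes C2–C3 (aldol addition) and O1–C8a (SNAr) in the same flask, from the N-tert-butanesulfinyl imine of an α-benzyloxy 2-fluoroaryl ketone and 3,4-bis(benzyloxy)benzaldehyde.
3. Enabling feature: C4 of ring C is bonded to C4a, the ring-A carbon ortho to C8a. At the C=N/C=O oxidation level C4 acidifies C3–H (C3 becomes the nucleophile) and activates C8a–F for ipso attack by the C2 alkoxide. The same C4, para to O7 through ring A, later gives the stabilised cation for the interflavan bond.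
4. Ring order: rings A and B and the whole lower unit (rings D, E, F) are bought; ring C is the only ring formed (step 3). C2 comes from the sulfinyl auxiliary, C3 from equilibration to trans, C4 from anti attack, and the lower C2/C3 from the chiral pool.

Key step: step 3

Remarks on the chemistry (assumptions):
- (+)-Afzelechin [(2R,3S)] is taken as a purchasable natural flavan-3-ol.
- The (R)-sulfinyl group is taken to deliver the (2R) centre through a closed, metal-bridged chair transition state with tert-butyl turned away from the aldehyde. If the sense were the opposite, the (S)-sulfinamide, also purchasable, would be used with no other change.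

**Route**

Step 1
Reactants: 1 4-(benzyloxy)-1-bromo-2-fluorobenzene; 2 2-(benzyloxy)-N-methoxy-N-methylacetamide
Product: 3 2-(benzyloxy)-1-[4-(benzyloxy)-2-fluorophenyl]ethan-1-one
Conditions: iPrMgCl·LiCl, THF, −15 → 0 °C; then 2, 0 → 23 °C; aq. NH4Cl
Reagents that add atoms: none
Why: Halogen–magnesium exchange of the aryl bromide (accelerated by the ortho fluorine, kept cold to avoid aryne formation) followed by acylation with the N-methoxy-N-methyl amide, whose chelated tetrahedral adduct prevents over-addition (Weinreb ketone synthesis).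

Step 2
Reactants: 3 2-(benzyloxy)-1-[4-(benzyloxy)-2-fluorophenyl]ethan-1-one; 4 (R)-2-methylpropane-2-sulfinamide
Product: 5 (R)-N-{(Z)-2-(benzyloxy)-1-[4-(benzyloxy)-2-fluorophenyl]ethylidene}-2-methylpropane-2-sulfinamide
Conditions: Ti(OEt)4, THF, 65 °C
Reagents that add atoms: none
Why: Ti(OEt)4-mediated condensation of a ketone with tert-butanesulfinamide (the water is scavenged by the titanium alkoxide) should give the N-sulfinyl ketimine with the sulfur configuration untouched and the sulfinyl group anti to the aryl ring.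

Step 3
Reactants: 5 (R)-N-{(Z)-2-(benzyloxy)-1-[4-(benzyloxy)-2-fluorophenyl]ethylidene}-2-methylpropane-2-sulfinamide; 6 3,4-bis(benzyloxy)benzaldehyde
Product: 10 (2R,3R)-3,7-bis(benzyloxy)-2-[3,4-bis(benzyloxy)phenyl]-2,3-dihydro-4H-chromen-4-one, via lithium aza-enolate 7 (not isolated), via lithium syn-aldolate 8 (not isolated), via cyclic N-sulfinyl ketimine 9 (not isolated)
Conditions: LiN(iPr)2, THF, −78 °C; then 6, −78 °C; DMPU, −78 → 23 °C; then 1 M aq. HCl, THF, 0 °C; then Et3N (cat.), CH2Cl2, 23 °C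
Reagents that add atoms: water, O
Why: Proposed new method: LiN(iPr)2 removes the C3–H acidified by the C4 sulfinyl imine, the aza-enolate 7 adds to aldehyde 6 through a closed six-membered chair transition state (C2–C3 bond), and the C2 alkoxide of 8 then attacks C8a, activated by the ortho C4=N acceptor, and expels fluoride through a Meisenheimer intermediate (O1–C8a bond). The closest known reaction types are the aldol addition of N-sulfinyl metalloenamines to aldehydes and the tandem aldol–SNAr annulation of 2-fluoroaryl ketones. Ring C closes in a 6-exo-trig addition–elimination mode. C2 is controlled by the sulfur stereocentre, which fixes the face of the aza-enolate offered to the lithium-bound aldehyde. C3 is controlled thermodynamically: it is epimerisable next to C4=N and C4=O and should settle trans-diequatorial to the C2 aryl group after hydrolysis of 9 (which returns the auxiliary) and the Et3N treatment. The step needs α-deprotonation to win over metalation of ring A and ring closure to win over retro-aldol scrambling of C2; the chelating sulfinyl imine/benzyloxy pair secures the first, and the ortho relation of C4 to C8a with fluoride as leaving group secures the second.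

Step 4
Reactants: 10 (2R,3R)-3,7-bis(benzyloxy)-2-[3,4-bis(benzyloxy)phenyl]-2,3-dihydro-4H-chromen-4-one
Product: 11 (2R,3S,4R)-3,7-bis(benzyloxy)-2-[3,4-bis(benzyloxy)phenyl]-3,4-dihydro-2H-chromen-4-ol
Conditions: NaBH4, MeOH–THF, 0 °C
Reagents that add atoms: none
Why: Hydride should add axially to the C4 carbonyl of the half-chair with the C2 and C3 substituents equatorial, giving mainly the equatorial 3,4-trans (4R) carbinol; the C4 configuration is of no consequence because this centre is ionised in step 6.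

Step 5
Reactants: 12 (+)-afzelechin, (2R,3S)-2-(4-hydroxyphenyl)-3,4-dihydro-2H-chromene-3,5,7-triol
Product: 13 (2R,3S)-5,7-bis(benzyloxy)-2-[4-(benzyloxy)phenyl]-3,4-dihydro-2H-chromen-3-ol
Conditions: BnBr, K2CO3, DMF, 0 → 23 °C
Reagents that add atoms: benzyl bromide, BrCc1ccccc1
Why: Williamson etherification under carbonate conditions ionises only the three phenols (O5, O7, O4'), so the secondary 3-OH stays free and both stereocentres are untouched.

Step 6
Reactants: 11 (2R,3S,4R)-3,7-bis(benzyloxy)-2-[3,4-bis(benzyloxy)phenyl]-3,4-dihydro-2H-chromen-4-ol; 13 (2R,3S)-5,7-bis(benzyloxy)-2-[4-(benzyloxy)phenyl]-3,4-dihydro-2H-chromen-3-ol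
Product: 14 (2R,3S)-5,7-bis(benzyloxy)-2-[4-(benzyloxy)phenyl]-8-{(2R,3S,4S)-3,7-bis(benzyloxy)-2-[3,4-bis(benzyloxy)phenyl]-3,4-dihydro-2H-chromen-4-yl}-3,4-dihydro-2H-chromen-3-ol
Conditions: 13 (3 equiv), TMSOTf (cat.), 4 Å molecular sieves, CH2Cl2, −78 → −40 °C; Et3N quench
Reagents that add atoms: none
Why: Lewis-acid ionisation of the C4 carbinol should give the O7-stabilised benzylic cation, which is captured in a Friedel–Crafts alkylation by C8 of ring D (the most nucleophilic position of 13) from the face anti to the 3-benzyloxy group, setting the 3,4-trans (4α, 4S) centre, while the excess of 13 suppresses oligomerisation.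

Step 7
Reactants: 14 (2R,3S)-5,7-bis(benzyloxy)-2-[4-(benzyloxy)phenyl]-8-{(2R,3S,4S)-3,7-bis(benzyloxy)-2-[3,4-bis(benzyloxy)phenyl]-3,4-dihydro-2H-chromen-4-yl}-3,4-dihydro-2H-chromen-3-ol
Product: 15 fisetinidol-(4α→8)-afzelechin, (2R,3S)-8-[(2R,3S,4S)-2-(3,4-dihydroxyphenyl)-3,7-dihydroxy-3,4-dihydro-2H-chromen-4-yl]-2-(4-hydroxyphenyl)-3,4-dihydro-2H-chromene-3,5,7-triol
Conditions: H2 (1 atm), Pd(OH)2 on carbon, THF–MeOH–H2O, 23 °C
Reagents that add atoms: none
Why: Hydrogenolysis of the seven benzyl ethers should free the six phenols and the upper 3-OH without touching the five ring stereocentres or the interflavan bond.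

**Compound list**

1 | 4-(benzyloxy)-1-bromo-2-fluorobenzene | Fc1cc(OCc2ccccc2)ccc1Br | starting material
2 | 2-(benzyloxy)-N-methoxy-N-methylacetamide | CON(C)C(=O)COCc1ccccc1 | starting material
3 | 2-(benzyloxy)-1-[4-(benzyloxy)-2-fluorophenyl]ethan-1-one | O=C(COCc1ccccc1)c1ccc(OCc2ccccc2)cc1F | intermediate
4 | (R)-2-methylpropane-2-sulfinamide | CC(C)(C)[S@@](=O)N | starting material
5 | (R)-N-{(Z)-2-(benzyloxy)-1-[4-(benzyloxy)-2-fluorophenyl]ethylidene}-2-methylpropane-2-sulfinamide (sulfur anti to the aryl ring) | CC(C)(C)[S@@](=O)/N=C(\COCc1ccccc1)c1ccc(OCc2ccccc2)cc1F | intermediate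
6 | 3,4-bis(benzyloxy)benzaldehyde | O=Cc1ccc(OCc2ccccc2)c(OCc2ccccc2)c1 | starting material
7 | lithium aza-enolate of 5, lithium [(R)-tert-butylsulfinyl]{(Z)-2-(benzyloxy)-1-[4-(benzyloxy)-2-fluorophenyl]ethenyl}azanide (formed in the flask) | CC(C)(C)[S@@](=O)N([Li])/C(=C\OCc1ccccc1)c1ccc(OCc2ccccc2)cc1F | intermediate
8 | lithium (1R,2R)-2-(benzyloxy)-1-[3,4-bis(benzyloxy)phenyl]-3-[4-(benzyloxy)-2-fluorophenyl]-3-{[(R)-tert-butylsulfinyl]imino}propan-1-olate, syn-aldolate (formed in the flask) | CC(C)(C)[S@@](=O)/N=C(/c1ccc(OCc2ccccc2)cc1F)[C@@H](OCc1ccccc1)[C@H](O[Li])c1ccc(OCc2ccccc2)c(OCc2ccccc2)c1 | intermediate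
9 | (R)-N-{(2R,3R)-3,7-bis(benzyloxy)-2-[3,4-bis(benzyloxy)phenyl]-2,3-dihydro-4H-chromen-4-ylidene}-2-methylpropane-2-sulfinamide, 2,3-cis (formed in the flask) | CC(C)(C)[S@@](=O)/N=C1/c2ccc(OCc3ccccc3)cc2O[C@H](c2ccc(OCc3ccccc3)c(OCc3ccccc3)c2)[C@@H]1OCc1ccccc1 | intermediate
10 | (2R,3R)-3,7-bis(benzyloxy)-2-[3,4-bis(benzyloxy)phenyl]-2,3-dihydro-4H-chromen-4-one, 2,3-trans | O=C1c2ccc(OCc3ccccc3)cc2O[C@H](c2ccc(OCc3ccccc3)c(OCc3ccccc3)c2)[C@H]1OCc1ccccc1 | intermediate
11 | (2R,3S,4R)-3,7-bis(benzyloxy)-2-[3,4-bis(benzyloxy)phenyl]-3,4-dihydro-2H-chromen-4-ol | O[C@@H]1c2ccc(OCc3ccccc3)cc2O[C@H](c2ccc(OCc3ccccc3)c(OCc3ccccc3)c2)[C@H]1OCc1ccccc1 | intermediate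
12 | (+)-afzelechin, (2R,3S)-2-(4-hydroxyphenyl)-3,4-dihydro-2H-chromene-3,5,7-triol | Oc1ccc([C@H]2Oc3cc(O)cc(O)c3C[C@@H]2O)cc1 | starting material
13 | (2R,3S)-5,7-bis(benzyloxy)-2-[4-(benzyloxy)phenyl]-3,4-dihydro-2H-chromen-3-ol | C(Oc1ccc([C@H]2Oc3cc(OCc4ccccc4)cc(OCc4ccccc4)c3C[C@@H]2O)cc1)c1ccccc1 | intermediate
14 | (2R,3S)-5,7-bis(benzyloxy)-2-[4-(benzyloxy)phenyl]-8-{(2R,3S,4S)-3,7-bis(benzyloxy)-2-[3,4-bis(benzyloxy)phenyl]-3,4-dihydro-2H-chromen-4-yl}-3,4-dihydro-2H-chromen-3-ol | C(Oc1ccc([C@H]2Oc3c(c(OCc4ccccc4)cc(OCc4ccccc4)c3[C@@H]3c4ccc(OCc5ccccc5)cc4O[C@H](c4ccc(OCc5ccccc5)c(OCc5ccccc5)c4)[C@H]3OCc3ccccc3)C[C@@H]2O)cc1)c1ccccc1 | intermediate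
15 | fisetinidol-(4α→8)-afzelechin, (2R,3S)-8-[(2R,3S,4S)-2-(3,4-dihydroxyphenyl)-3,7-dihydroxy-3,4-dihydro-2H-chromen-4-yl]-2-(4-hydroxyphenyl)-3,4-dihydro-2H-chromene-3,5,7-triol | Oc1ccc([C@H]2Oc3c(c(O)cc(O)c3[C@@H]3c4ccc(O)cc4O[C@H](c4ccc(O)c(O)c4)[C@H]3O)C[C@@H]2O)cc1 | target

**Count and risks**

Total step count: 7. Longest linear sequence: 6 steps (steps 1, 2, 3, 4, 6, 7).

Steps most likely to fail:

1. Step 3 (Proposed new method). The lithium aldolate may revert by retro-aldol before the ring closes, so that auxiliary control at C2 is lost. Ring A may also be metalated next to fluorine and go on to an aryne, or the ipso substitution may be too slow with a lithium alkoxide. The fallback uses known chemistry, sets out from aldehyde 6 and comes back at 10. Purchasable 1-[4-(benzyloxy)-2-hydroxyphenyl]ethan-1-one would be protected (MOMCl, iPr2NEt, CH2Cl2) to 1-[4-(benzyloxy)-2-(methoxymethoxy)phenyl]ethan-1-one F1. Claisen–Schmidt condensation with 6 (KOH, EtOH) would give the chalcone (E)-1-[4-(benzyloxy)-2-(methoxymethoxy)phenyl]-3-[3,4-bis(benzyloxy)phenyl]prop-2-en-1-one F2. Juliá–Colonna epoxidation (poly-L-leucine, urea–H2O2, DBU, THF) would give [(2R,3S)-3-(3,4-bis(benzyloxy)phenyl)oxiran-2-yl][4-(benzyloxy)-2-(methoxymethoxy)phenyl]methanone F3. HCl in MeOH–THF would remove the MOM group and let the freed phenol open the epoxide at the benzylic carbon with inversion, giving (2R,3R)-7-(benzyloxy)-2-[3,4-bis(benzyloxy)phenyl]-3-hydroxy-2,3-dihydro-4H-chromen-4-one F4. Benzylation of the 3-OH (BnBr, Ag2O, CH2Cl2) would return to 10.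

2. Step 6. The C4 cation may be captured with poor facial selectivity (4β attack) or through C6 of ring D, and the product may be alkylated again to oligomers. The fallback sets out from 10 and comes back at 15, with the phenols free during the coupling. Hydrogenolysis of 10 (H2, Pd on carbon, EtOAc–MeOH) would give (+)-fustin, (2R,3R)-2-(3,4-dihydroxyphenyl)-3,7-dihydroxy-2,3-dihydro-4H-chromen-4-one F5. NaBH4 in EtOH would reduce it to (+)-mollisacacidin, (2R,3S,4R)-2-(3,4-dihydroxyphenyl)-3,4-dihydro-2H-chromene-3,4,7-triol F6. This would be condensed with unprotected 12 in 0.1 M aq. HCl at 23 °C (the classical acid-catalysed flavan-3,4-diol/flavan-3-ol condensation), and the (4α→8) product 15 separated on Sephadex LH-20.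

3. Step 7. Reduction may go too far (hydrogenolytic opening of the benzylic C2–O1 bonds of rings C and F), or cleavage of the seven benzyl ethers may stall on the poorly soluble partly debenzylated material. The fallback sets out from 14 and comes back at 15 by a non-reductive Lewis-acid dealkylation: BCl3 with pentamethylbenzene as benzyl-cation scavenger in CH2Cl2 at −78 °C. The acid-resistant 5-deoxy interflavan bond should survive, and no new compound is made on the way (none F0).

Further compounds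
F1 | step 3 | 1-[4-(benzyloxy)-2-(methoxymethoxy)phenyl]ethan-1-one | CC(=O)c1ccc(OCc2ccccc2)cc1OCOC
F2 | step 3 | (E)-1-[4-(benzyloxy)-2-(methoxymethoxy)phenyl]-3-[3,4-bis(benzyloxy)phenyl]prop-2-en-1-one | COCOc1cc(OCc2ccccc2)ccc1C(=O)/C=C/c1ccc(OCc2ccccc2)c(OCc2ccccc2)c1
F3 | step 3 | [(2R,3S)-3-(3,4-bis(benzyloxy)phenyl)oxiran-2-yl][4-(benzyloxy)-2-(methoxymethoxy)phenyl]methanone | COCOc1cc(OCc2ccccc2)ccc1C(=O)[C@@H]1O[C@H]1c1ccc(OCc2ccccc2)c(OCc2ccccc2)c1
F4 | step 3 | (2R,3R)-7-(benzyloxy)-2-[3,4-bis(benzyloxy)phenyl]-3-hydroxy-2,3-dihydro-4H-chromen-4-one | O=C1c2ccc(OCc3ccccc3)cc2O[C@H](c2ccc(OCc3ccccc3)c(OCc3ccccc3)c2)[C@H]1O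
F5 | step 6 | (+)-fustin, (2R,3R)-2-(3,4-dihydroxyphenyl)-3,7-dihydroxy-2,3-dihydro-4H-chromen-4-one | O=C1c2ccc(O)cc2O[C@H](c2ccc(O)c(O)c2)[C@H]1O
F6 | step 6 | (+)-mollisacacidin, (2R,3S,4R)-2-(3,4-dihydroxyphenyl)-3,4-dihydro-2H-chromene-3,4,7-triol | O[C@@H]1c2ccc(O)cc2O[C@H](c2ccc(O)c(O)c2)[C@H]1O
F0 | step 7 | none | none
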